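## Structural features

Agrimol B is a linear trimer of acylphloroglucinol units: three fully substituted benzene rings joined as ring A–CH2–ring B–CH2–ring C, with no fused or heterocyclic ring. Ring B is the central 2,4,6-trihydroxyphenyl ketone; its two remaining ring carbons each carry one bridge methylene, and its acyl group is (2S)-2-methylbutanoyl. Rings A and C are identical: going round either ring from the bridge carbon, the substituents are OH, butanoyl, OMe, C-methyl, OH, so the methoxy carbon lies between the acyl carbon and the methyl carbon, and the bridge carbon lies between the two hydroxylated carbons. The only stereocentre is the α-carbon of the ring B ketone; it has no stereogenic neighbour, but it is a tertiary, enolisable C–H next to an aryl ketone and is the single stereochemical liability. The fragile elements are the electron-rich diarylmethane links (cleaved and redistributed through ortho-quinone methides under acid, base or heat), the air-sensitive polyphenol array, and the methoxy group ortho to a ketone, which strong Lewis acids cleave. The real difficulty is the oxygen pattern of rings A and C: of three ring oxygens only the most hindered, chelated one, between acyl and C-methyl, is methylated, and direct methylation of a triol cannot be expected to deliver that. The key step exploits the C(methyl)–C(OMe)–C(acyl) triad: it maps onto C2, C3 and C4 of the γ-acylated methyl enol ether of methyl 2-methyl-3-oxobutanoate, so the methyl ether exists before the ring does and the ester carbon C1 becomes the hydroxylated ring carbon next to the C-methyl group. The near twofold symmetry, broken only by the stereocentre, lets both bridges be made from two identical outer-ring halves.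

## Logic of the disconnections

19 ⇒ 12 (twice) + 16. The two bonds from the bridge methylene carbons to ring B are cut. Because rings A and C are identical, this gives one electrophilic half twice (12, acting through 17) and one nucleophile (16), and the stereocentre stays in the smaller fragment and meets one step only. A trimer of 49 heavy atoms falls into building blocks of 20 and 15 heavy atoms. The forward step must alkylate carbon, not oxygen, at both open positions of ring B (through 18), must not exchange bridges once formed, and must leave the ketone α-carbon untouched.

12 ⇒ 11. The bond between the ring carbon and the aminomethyl carbon is cut. 11 has a single unsubstituted ring carbon, flanked by two hydroxyl groups, so the position is not in question. The forward step must stop at one aminomethylation and must not join two molecules of 11 through one methylene.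

11 ⇒ 9 (by way of 10). A carboxyl carbon is put back on the free ring carbon; the ring–CO2Me bond of 9 is the one the forward step breaks. The ester is kept because it makes the ring-forming carbon nucleophilic in the next disconnection. The forward step must hydrolyse a hindered, chelated ester and decarboxylate without losing the ketone side chain.

9 ⇒ 8. The ring bond between the ester-bearing carbon and the hydroxylated carbon next to the C-methyl group is cut. The hexasubstituted arene, with its oxygen-differentiation problem, becomes an open chain in which every substituent, the methyl ether included, already sits on the right carbon. The forward step must close through carbon, and only through the doubly activated methylene.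

8 ⇒ 6 + 7. The bond between C4 and the C5 carbonyl carbon is cut. C4 of 6 is its only methylene activated from both sides, and 7 brings C5–C7, with the future ring carbon and its ester, in one piece. The forward step must acylate carbon, not the enolate oxygen, and the enolate must not lactonise onto C1.

6 ⇒ 3 + 4. The bond between the γ-carbon (C4) and the ketone carbon (C5) is cut. This leaves the four-carbon enol ether that carries the methyl, methoxy and ester carbons in their final order, plus a simple acyl donor. The forward step must react through the γ-carbon and acylate once only.

3 ⇒ 1 (by way of 2). The enol ether C–O bond at C3 is cut, which returns 1. This is the point at which the oxygen that ends up methylated in rings A and C is marked. The forward step should give the E isomer, with ester and C4 on the same side.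

16 ⇒ 13 + 14 (by way of 15). The aryl–carbonyl bond is cut. The three ring positions of 14 are equivalent and the stereocentre is bought with 13. The forward step must acylate carbon once and must not racemise the α-carbon.

## Other disconnections considered

Alternative 1: Both outer rings are cut at once. In each, the bond between the phenol carbon and the bridge-bearing carbon and the bond between the siloxy carbon and the methyl-bearing carbon are removed. This leaves ring B as the bis(siloxyalkyne) A2 and two molecules of the cyclobutenone A3. In the forward direction, heating A2 with two equivalents of A3 would run a pericyclic cascade in each arm (ring opening of A3 to a vinylketene, [2+2] addition to the siloxyalkyne, a second four-electron ring opening, six-electron electrocyclisation, tautomerisation) and give the bis-resorcinol A1.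
- In its favour: the bridges exist before the outer rings, so no quinone methide coupling and no bridge exchange is needed. The regiochemistry is fixed by the mechanism, and the three oxygens of each outer ring emerge differentiated (free OH, OMe, silyl ether).
- Against it here: A1 carries none of the three acyl groups. They would have to be introduced late onto an acid-sensitive, benzyl-protected trimer, including the α-chiral one on a ring B carbon flanked by two benzyloxy groups. Several deprotections follow, A2 needs a multistep preparation, and two benzannulations must both succeed in one molecule.
- Comparison: on structure, the chosen plan delivers the outer ring with acyl, C-methyl and methoxy already in place, whereas A1 has only the last two. On mechanism, the pericyclic cascade has no carbon-versus-oxygen ambiguity and avoids the bridge-forming end game; on both points it is the better of the two. On step economy the chosen plan (eight steps) should be clearly shorter, and it brings in the stereocentre under milder conditions.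

Alternative 2: Ring B is cut at the ring bond between the acyl-bearing carbon and one hydroxylated carbon. This unfolds A4 (identical with 16) into the pyrone A5, which would come from the dianion of A6 and the acyl group of 13. In the forward direction Mg(OMe)2 in methanol would open the lactone of A5, and within the chelated open chain the methylene between the two ketones would attack the new ester carbonyl (Claisen closure) to give A4.
- In its favour: it is biomimetic, uses cheap materials, avoids AlCl3 and acylium chemistry next to the stereocentre, and magnesium chelation steers towards Claisen rather than aldol closure.
- Against it here: it addresses ring B, which is the easy ring (one Friedel–Crafts step in the chosen plan), and takes two to three steps to do so. The stereocentre would sit α to a ketone through dianion chemistry and hours of basic methanol, and aldol closure to a resorcylate competes. It contributes nothing to rings A and C or to the bridges.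
- Comparison: on structure it gives the same compound as 16. On mechanism it is of the same kind as the chosen key step (Claisen-type aromatisation of a masked polyketide chain) and is the better on one point, the absence of a strong Lewis acid. On step economy it is worse by one or two steps. It could stand in for step 7 but cannot replace the chosen plan.

Alternative 3: The outer ring is cut between the acyl-bearing and the methoxy-bearing carbons, which leads back to the 2-methoxy-4-pyranone A8. In the forward direction catalytic NaOMe would add to C2 of A8 and open the ring; the side-chain methylene carbanion would then add to the same carbon and expel methoxide. The result is a net isomerisation to A7 (identical with 11).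
- In its favour: it reaches 11 directly, with no ester to remove, using catalytic base and losing no atoms. The methyl ether is fixed before the benzene ring exists, which makes it the equal of the chosen plan on that central point.
- Against it here: the methoxy-bearing carbon is itself the electrophilic centre. The methyl ether survives only if closure occurs at the ring-opened ketene acetal stage; if that stage is intercepted as an ordinary ester, Claisen closure would leave a free hydroxyl where the methoxy group is needed. A8 in turn requires O-methylation of an ambident 4-hydroxy-2-pyranone anion at the ring carbonyl oxygen with a hard methylating agent, plus a side-chain acylation. Aldol-type closures of the opened chain also compete.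
- Comparison: on structure the product is the chosen arene without the carboxyl group. On mechanism the chosen plan is safer, because there the methoxy carbon is a spectator and the fate of the methyl ether does not depend on the pathway. On step economy this alternative is equal or better: one step fewer after ring formation and a precursor of similar length.

Key step: step 4

Remarks on the chemistry, made before the steps:
- Assumption: 4 is taken as a catalogue reagent; otherwise it is one step from butanoyl chloride and MeNH(OMe)·HCl.
- Metal enolates and phenoxides are treated as ionised forms of the numbered compounds and carry no numbers of their own.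
- Two facts about 8 on which the steps depend: its most acidic position is C4 (between the two ketone carbons), not the C6 methylene that has to attack; and the C6-to-C1 closure is not the only six-membered C–C closure the chain allows, because the α-methylene of the butanoyl group is also six atoms from C1. Both are treated as selectivity questions in step 4.
- The enol geometry drawn for 8 is one hydrogen-bonded tautomer and has no stereochemical meaning; only the E geometry of the C2=C3 enol ether matters.
- Two choices on the way to 8 are meant to make it safer. A Weinreb amide is used for the γ-acylation, so there is no over-acylation and no warm basic ketone enolate. The stronger soft-enolisation system MgBr2·OEt2/i-Pr2NEt is used for the C-acylation, because 6 is only a vinylogous 1,3-dicarbonyl compound.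

## Route

Step 1
Reactants: 1 methyl 2-methyl-3-oxobutanoate (racemic)
Product: 3 methyl (2E)-3-methoxy-2-methylbut-2-enoate, via methyl 3,3-dimethoxy-2-methylbutanoate 2 (not isolated)
Conditions: HC(OMe)3, cat. H2SO4, MeOH, rt; then slow distillation (−MeOH)
Reagents that add atoms: trimethyl orthoformate, COC(OC)OC
Why: Acid-catalysed ketalisation with the orthoformate (which also scavenges water) gives 2, and distillation from the acid eliminates methanol to the conjugated enol ether (enol ether formation via the dimethyl ketal); the E isomer, methoxy trans to ester, is the thermodynamically preferred one, and the stereocentre of racemic 1 becomes sp2, so its configuration is irrelevant.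

Step 2
Reactants: 3 methyl (2E)-3-methoxy-2-methylbut-2-enoate; 4 N-methoxy-N-methylbutanamide
Product: 6 methyl (2E)-3-methoxy-2-methyl-5-oxooct-2-enoate, via lithium hemiaminal alkoxide 5 (not isolated)
Conditions: LiN(i-Pr)2 (1.1 equiv), THF, −78 °C; then 4, −78 to −40 °C; AcOH, −78 °C
Reagents that add atoms: none
Why: LiN(i-Pr)2 removes a proton from the γ-methyl group, which is cis to the ester, and the extended lithium enolate of 3 attacks the Weinreb amide through its γ-carbon, because the α-carbon is blocked by the C2 methyl group and γ-attack keeps the enol ether conjugated (vinylogous Claisen acylation, Weinreb ketone synthesis). The chelated tetrahedral adduct 5 cannot be acylated again and releases the ketone only at the cold acidic quench, so the δ-keto enoate never meets base warm enough to lactonise onto the C1 ester.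

Step 3
Reactants: 6 methyl (2E)-3-methoxy-2-methyl-5-oxooct-2-enoate; 7 methyl 3-chloro-3-oxopropanoate
Product: 8 dimethyl (2E)-4-(1-hydroxybutylidene)-3-methoxy-2-methyl-5-oxohept-2-enedioate (enol form of the 4-butanoyl keto diester)
Conditions: MgBr2·OEt2 (2.5 equiv), i-Pr2NEt (3 equiv), CH2Cl2, 0 °C; slow addition of 7; cold 1 M HCl work-up
Reagents that add atoms: none
Why: MgBr2·OEt2 with i-Pr2NEt enolises the ketone of 6 reversibly (soft enolisation), and the enolate that accumulates is the conjugated one at C4, the methylene between the ketone and the vinylogous ester. Bromomagnesium enolates are acylated by acid chlorides at carbon (C-acylation of ketones and 1,3-dicarbonyl compounds under MgX2/amine conditions), and the more acidic product is held as a chelate that resists a second acylation.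

Step 4
Reactants: 8 dimethyl (2E)-4-(1-hydroxybutylidene)-3-methoxy-2-methyl-5-oxohept-2-enedioate
Product: 9 methyl 3-butanoyl-2,6-dihydroxy-4-methoxy-5-methylbenzoate
Conditions: NaOMe (4 equiv), MeOH (about 0.05 M in 8), 0 °C to 65 °C, Ar; then cold 1 M HCl
Reagents that add atoms: none
Why: NaOMe first ionises 8 at C4; the reacting species is the C6 carbanion (C6 is the methylene between the C5 ketone and the C7 ester), present as the minor tautomer of the monoanion or as the dianion, which adds to the C1 ester carbonyl held cis to C4 by the E enol ether, expels methoxide and gives a cyclohexenedione that tautomerises to the arene and is deprotonated to the disodium bis-phenoxide of 9. The closest known reactions are the Dieckmann–Claisen aromatisation of 3,5-dioxo diesters to phloroglucinol carboxylates and the base-induced conversion of 4-methoxy-2-pyranones with oxoalkyl side chains into phloroglucinol methyl ethers, in which a carbanion likewise attacks the carbonyl of a β-methoxy enoate. The single ring is closed in the 6-exo-trig mode (C6 onto C1, carbonyl oxygen outside the ring). No stereocentre is formed; the enol ether geometry vanishes in the arene, and a Z isomer would be equilibrated by reversible conjugate addition of methoxide at C3. The step needs carbon to win over oxygen: the enolate oxygens at C5 and at the butanoyl carbon can also reach C1 and give 2-pyranones, but in NaOMe/MeOH such lactones are reopened by methoxide, whereas C-closure ends in an aromatic bis-phenoxide that cannot revert. It also needs C6 to win over the α-methylene of the butanoyl group, which could close a six-membered ring onto C1 as well; that carbon is activated by one carbonyl only and is far less acidic than C6. Excess methoxide keeps 8 fully enolised at C4, which protects the 2-acyl-1,3-dicarbonyl unit against retro-Claisen cleavage, and methoxide matches both esters, so ester exchange is invisible. The methoxy-bearing C3 is a spectator throughout, which is why the methyl ether arrives in the ring untouched.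

Step 5
Reactants: 9 methyl 3-butanoyl-2,6-dihydroxy-4-methoxy-5-methylbenzoate
Product: 11 1-(4,6-dihydroxy-2-methoxy-3-methylphenyl)butan-1-one, via 3-butanoyl-2,6-dihydroxy-4-methoxy-5-methylbenzoic acid 10 (not isolated)
Conditions: 2 M aq NaOH, 90 °C, Ar; then HCl to pH 2, 60 °C
Reagents that add atoms: none
Why: Hydroxide hydrolyses the ester to the salt of 10; on acidification the electron-rich ring is protonated at the carboxyl-bearing carbon and the resulting β-keto acid tautomer loses CO2 on gentle warming (saponification and protodecarboxylation of a 2,6-dihydroxybenzoic acid). The aryl methyl ether and the chelated aryl ketone should tolerate aqueous alkali when air is excluded.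

Step 6
Reactants: 11 1-(4,6-dihydroxy-2-methoxy-3-methylphenyl)butan-1-one
Product: 12 1-{3-[(dimethylamino)methyl]-2,4-dihydroxy-6-methoxy-5-methylphenyl}butan-1-one
Conditions: 37% aq CH2O (1.1 equiv) premixed with 40% aq Me2NH (1.5 equiv), EtOH, 0 °C to rt
Reagents that add atoms: formaldehyde, C=O; dimethylamine, CNC
Why: Phenolic Mannich reaction: the iminium ion from formaldehyde and dimethylamine attacks the one unsubstituted ring carbon of 11, which lies between two hydroxyl groups, so there is no regiochemical choice. Premixing amine and aldehyde keeps free formaldehyde low and so disfavours methylene bridging between two molecules of 11.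

Step 7
Reactants: 13 (2S)-2-methylbutanoic acid; 14 benzene-1,3,5-triol (phloroglucinol, anhydrous)
Product: 16 (2S)-2-methyl-1-(2,4,6-trihydroxyphenyl)butan-1-one, via (2S)-2-methylbutanoyl chloride 15 (not isolated)
Conditions: (COCl)2, cat. DMF, CH2Cl2, 0 °C to rt; then 14, AlCl3 (3.5 equiv), CH2Cl2/PhNO2, 0 °C to rt; ice/HCl
Reagents that add atoms: none
Why: (COCl)2 with catalytic DMF converts 13 into 15 without base, and AlCl3 then promotes Friedel–Crafts C-acylation of 14, whose three ring positions are equivalent and whose monoketone is deactivated towards a second acylation. The stereocentre is bought with 13 and is not a reacting centre; low temperature and the absence of amine base are meant to keep ketene formation and enolisation, the two racemisation channels, slow.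

Step 8
Reactants: 12 1-{3-[(dimethylamino)methyl]-2,4-dihydroxy-6-methoxy-5-methylphenyl}butan-1-one (2.2 equiv); 16 (2S)-2-methyl-1-(2,4,6-trihydroxyphenyl)butan-1-one
Product: 19 agrimol B [(2S)-1-{3,5-bis[(3-butanoyl-2,6-dihydroxy-4-methoxy-5-methylphenyl)methyl]-2,4,6-trihydroxyphenyl}-2-methylbutan-1-one], via ortho-quinone methide 17 (not isolated), via mono-bridged diarylmethane 18 (not isolated)
Conditions: 1,4-dioxane, 90 °C, Ar; slow addition of 12 to 16
Reagents that add atoms: none
Why: On heating, the ortho-hydroxybenzylamine 12 loses dimethylamine to give ortho-quinone methide 17, which is attacked at its methylene carbon by a nucleophilic ring carbon of 16 (conjugate addition with rearomatisation of both rings); the same event at the second open position of 18 gives 19. Slow addition keeps 17 dilute beside the better nucleophile, and the medium stays neutral to weakly basic, where the ring B ketone is partly a phenoxide (a vinylogous carboxylate) that resists α-deprotonation, so the stereocentre should be retained.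

## Compound list

1 | methyl 2-methyl-3-oxobutanoate (racemic) | COC(=O)C(C)C(C)=O | starting material
2 | methyl 3,3-dimethoxy-2-methylbutanoate (racemic) | COC(=O)C(C)C(C)(OC)OC | intermediate (not isolated)
3 | methyl (2E)-3-methoxy-2-methylbut-2-enoate | COC(=O)/C(C)=C(/OC)C | intermediate
4 | N-methoxy-N-methylbutanamide | CCCC(=O)N(C)OC | starting material
5 | lithium (2E)-1,3-dimethoxy-5-[methoxy(methyl)amino]-2-methyl-1-oxooct-2-en-5-olate (racemic at C5) | COC(=O)/C(C)=C(/OC)CC([O-])(CCC)N(C)OC.[Li+] | intermediate (not isolated)
6 | methyl (2E)-3-methoxy-2-methyl-5-oxooct-2-enoate | COC(=O)/C(C)=C(/OC)CC(=O)CCC | intermediate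
7 | methyl 3-chloro-3-oxopropanoate | COC(=O)CC(=O)Cl | starting material
8 | dimethyl (2E)-4-(1-hydroxybutylidene)-3-methoxy-2-methyl-5-oxohept-2-enedioate (enol form of the 4-butanoyl keto diester) | COC(=O)/C(C)=C(/OC)\C(C(=O)CC(=O)OC)=C(\O)CCC | intermediate
9 | methyl 3-butanoyl-2,6-dihydroxy-4-methoxy-5-methylbenzoate | COC(=O)c1c(O)c(C(=O)CCC)c(OC)c(C)c1O | intermediate
10 | 3-butanoyl-2,6-dihydroxy-4-methoxy-5-methylbenzoic acid | OC(=O)c1c(O)c(C(=O)CCC)c(OC)c(C)c1O | intermediate (not isolated)
11 | 1-(4,6-dihydroxy-2-methoxy-3-methylphenyl)butan-1-one | CCCC(=O)c1c(O)cc(O)c(C)c1OC | intermediate
12 | 1-{3-[(dimethylamino)methyl]-2,4-dihydroxy-6-methoxy-5-methylphenyl}butan-1-one | CCCC(=O)c1c(O)c(CN(C)C)c(O)c(C)c1OC | intermediate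
13 | (2S)-2-methylbutanoic acid | CC[C@H](C)C(=O)O | starting material
14 | benzene-1,3,5-triol (phloroglucinol) | Oc1cc(O)cc(O)c1 | starting material
15 | (2S)-2-methylbutanoyl chloride | CC[C@H](C)C(=O)Cl | intermediate (not isolated)
16 | (2S)-2-methyl-1-(2,4,6-trihydroxyphenyl)butan-1-one | Oc1cc(O)c(C(=O)[C@@H](C)CC)c(O)c1 | intermediate
17 | 4-butanoyl-3-hydroxy-5-methoxy-6-methyl-2-methylidenecyclohexa-3,5-dien-1-one | C=C1C(=O)C(C)=C(OC)C(C(=O)CCC)=C1O | intermediate (not isolated)
18 | (2S)-1-{3-[(3-butanoyl-2,6-dihydroxy-4-methoxy-5-methylphenyl)methyl]-2,4,6-trihydroxyphenyl}-2-methylbutan-1-one | CCCC(=O)c1c(O)c(Cc2c(O)cc(O)c(C(=O)[C@@H](C)CC)c2O)c(O)c(C)c1OC | intermediate (not isolated)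
19 | agrimol B, (2S)-1-{3,5-bis[(3-butanoyl-2,6-dihydroxy-4-methoxy-5-methylphenyl)methyl]-2,4,6-trihydroxyphenyl}-2-methylbutan-1-one | CCCC(=O)c1c(O)c(Cc2c(O)c(Cc3c(O)c(C)c(OC)c(C(=O)CCC)c3O)c(O)c(C(=O)[C@@H](C)CC)c2O)c(O)c(C)c1OC | target

## Step count and least certain steps

Total step count: 8. Longest linear sequence: 7 steps (steps 1–6 and 8); step 7 is a one-step side branch.

Least certain steps, in route order.

**Step 3 (C-acylation of 6).** The most likely failure is acylation at the enolate oxygen, or ring closure of the enolate oxygen onto the C1 ester before acylation. The enolate of 6 is a vinylogous, weakly nucleophilic carbon enolate whose oxygen sits six atoms from C1. Loss of HCl from 7 to a ketene that oligomerises would in addition starve the reaction.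

The fallback inverts the order of the two acylations, so that C4 becomes the terminal and most nucleophilic site of a β-keto ester dianion. It sets out from 3 and returns at 8. The lithium enolate of 3 (LiN(i-Pr)2, THF, −78 °C) would be carboxylated at the γ-carbon with CO2 to give (3E)-3,5-dimethoxy-4-methyl-5-oxopent-3-enoic acid F1. Activation of F1 with 1,1'-carbonyldiimidazole and reaction with Mg(O2CCH2CO2Me)2 (decarboxylative Claisen homologation of the acyl imidazolide) would give dimethyl (2E)-3-methoxy-2-methyl-5-oxohept-2-enedioate F2. Double deprotonation of F2 (LiN(i-Pr)2, 2.1 equiv, THF, −78 °C) places the second charge on C4, which would attack 4; AcOH quench then gives 8. Three steps replace steps 2 and 3, and the acylating agent can only react at carbon.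

**Step 4 (key step).** Two processes are most likely to go wrong. The first is cleavage of a C4–acyl bond by methoxide (retro-Claisen of the 2-acyl-1,3-dicarbonyl unit), which could outrun a slow closure. The closure may be slow because the first negative charge settles on C4 and not on the attacking C6, and because the C1 carbonyl is a deactivated vinylogous carbonate. The second is persistent closure through oxygen.

The fallback closes the ring before the butanoyl group is present. It sets out from 3 and returns at 9. 3 would be taken, as in the fallback to step 3, to dimethyl (2E)-3-methoxy-2-methyl-5-oxohept-2-enedioate F2, in which C6 is the most acidic carbon and no 2-acyl-1,3-dicarbonyl unit exists. NaOMe in MeOH should then close F2 to methyl 2,6-dihydroxy-4-methoxy-3-methylbenzoate F3. Friedel–Crafts butanoylation at the only free ring position of F3 (butanoyl chloride, TiCl4, CH2Cl2, 0 °C) would give 9. TiCl4 at low temperature is chosen over AlCl3 to avoid cleaving the methoxy group that ends up ortho to the new ketone. This fallback answers the failure modes that stem from the triply substituted C4; it would not help if attack on the enol-ether-conjugated ester fails as such.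

**Step 7 (Friedel–Crafts acylation).** The most likely failure is partial racemisation, by enolisation of the acylium/ketene derived from 15 or of the AlCl3-bound ketone during a slow acylation.

The fallback replaces electrophilic acylation by addition of an aryllithium to a Weinreb amide, with no Lewis acid. It sets out from 14 and 13 and returns at 16. 14 would be protected (chloromethyl methyl ether, i-Pr2NEt) as 1,3,5-tris(methoxymethoxy)benzene F4. 13 would be converted (1,1'-carbonyldiimidazole, then MeNH(OMe)·HCl) into (2S)-N-methoxy-N,2-dimethylbutanamide F5. Lithiation of F4 between two acetal oxygens (n-BuLi, THF, 0 °C) and addition to F5 would give (2S)-2-methyl-1-[2,4,6-tris(methoxymethoxy)phenyl]butan-1-one F6. HCl in MeOH at rt would remove the three acetals and give 16. This costs four steps instead of one.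

**Step 8 (double coupling).** The most likely failures are exchange of bridges by ipso attack of 17 on 12 or on a product (which leads to symmetrical coupling), and a stall after the first alkylation. Both arise because every component is an electron-rich phenol able to form or accept a quinone methide.

The fallback reverses the roles, so that the scarce nucleophilic positions are on the component used in excess. It sets out from 16 (with 11 as partner) and returns at 19. Twofold Mannich reaction of 16 (CH2O, Me2NH, 2.2 equiv each, EtOH) would give (2S)-1-{3,5-bis[(dimethylamino)methyl]-2,4,6-trihydroxyphenyl}-2-methylbutan-1-one F7. Heating F7 with an excess of 11 (3–4 equiv) in 1,4-dioxane would give 19, and surplus 11, which has only one reactive ring position, would be recovered.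

## Further compounds

F1 | step 3 | (3E)-3,5-dimethoxy-4-methyl-5-oxopent-3-enoic acid | COC(=O)/C(C)=C(/OC)CC(=O)O
F2 | step 3 | dimethyl (2E)-3-methoxy-2-methyl-5-oxohept-2-enedioate | COC(=O)/C(C)=C(/OC)CC(=O)CC(=O)OC
F3 | step 4 | methyl 2,6-dihydroxy-4-methoxy-3-methylbenzoate | COC(=O)c1c(O)cc(OC)c(C)c1O
F4 | step 7 | 1,3,5-tris(methoxymethoxy)benzene | COCOc1cc(OCOC)cc(OCOC)c1
F5 | step 7 | (2S)-N-methoxy-N,2-dimethylbutanamide | CC[C@H](C)C(=O)N(C)OC
F6 | step 7 | (2S)-2-methyl-1-[2,4,6-tris(methoxymethoxy)phenyl]butan-1-one | CC[C@H](C)C(=O)c1c(OCOC)cc(OCOC)cc1OCOC
F7 | step 8 | (2S)-1-{3,5-bis[(dimethylamino)methyl]-2,4,6-trihydroxyphenyl}-2-methylbutan-1-one | CC[C@H](C)C(=O)c1c(O)c(CN(C)C)c(O)c(CN(C)C)c1O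
A1 | alternative 1 | 2,2'-{[2,4,6-tris(benzyloxy)-1,3-phenylene]bis(methylene)}bis[5-methoxy-4-methyl-3-(triisopropylsilyloxy)phenol] | Oc1cc(OC)c(C)c(O[Si](C(C)C)(C(C)C)C(C)C)c1Cc2c(OCc3ccccc3)cc(OCc4ccccc4)c(Cc5c(O)cc(OC)c(C)c5O[Si](C(C)C)(C(C)C)C(C)C)c2OCc6ccccc6
A2 | alternative 1 | 1,3,5-tris(benzyloxy)-2,4-bis{3-[tri(propan-2-yl)silyloxy]prop-2-yn-1-yl}benzene | CC(C)[Si](C(C)C)(C(C)C)OC#CCc1c(OCc2ccccc2)cc(OCc3ccccc3)c(CC#CO[Si](C(C)C)(C(C)C)C(C)C)c1OCc4ccccc4
A3 | alternative 1 | 3-methoxy-2-methylcyclobut-2-en-1-one | COC1=C(C)C(=O)C1
A4 | alternative 2 | (2S)-2-methyl-1-(2,4,6-trihydroxyphenyl)butan-1-one (identical with 16) | Oc1cc(O)c(C(=O)[C@@H](C)CC)c(O)c1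
A5 | alternative 2 | 4-hydroxy-6-[(3S)-3-methyl-2-oxopentyl]-2H-pyran-2-one | CC[C@H](C)C(=O)CC1=CC(O)=CC(=O)O1
A6 | alternative 2 | 4-hydroxy-6-methyl-2H-pyran-2-one | CC1=CC(O)=CC(=O)O1
A7 | alternative 3 | 1-(4,6-dihydroxy-2-methoxy-3-methylphenyl)butan-1-one (identical with 11) | CCCC(=O)c1c(O)cc(O)c(C)c1OC
A8 | alternative 3 | 2-methoxy-3-methyl-6-(2-oxopentyl)-4H-pyran-4-one | CCCC(=O)CC1=CC(=O)C(C)=C(OC)O1
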